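The route rests on opening rings A and C at C10, the carbinol carbon shared by the cyclohexane ring A, the cyclohexene ring B and the furan-fused seven-membered ring C (target numbering: C9 = methyl-bearing quaternary carbon, C1 = ring B methine, C16 = furan C-2). One hydrogen-atom-transfer radical bicyclisation forms C9–C10 and C1–C16: a tertiary C9 radical adds 6-exo to C10, the oxygen-bearing β-carbon of a vinylogous ester in ring B, and the resulting C1 radical closes ring C on the furan. The precursor is a monocarbocyclic lactone whose side chain carries a 1,1-disubstituted alkene and a 3-furyl carbinol.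

Key step: step 13

Numbering used throughout (target numbering): C1–C5 and C10 form ring B, C5–C10 ring A; C11 is the CH2 next to the ketone carbon C12; C13 is furan C-3 and C16 furan C-2; C17 is the methyl on C8, C20 the methyl on C9; C18 is the lactone carbonyl and C19 the lactone CH2.

Assumption 1: the amide enolate in step 3 is taken to be allylated on the face away from the methoxymethyl arm of the (S)-auxiliary, giving the C5 configuration drawn; if the sense were opposite, the (R)-auxiliary would be used.

Assumption 2: (S)-TRIP is taken to give the (7R,8S) adduct in step 10; otherwise its enantiomer would be used.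

Step 1
Reactants: 1 7-hydroxyisobenzofuran-1(3H)-one (7-hydroxyphthalide)
Product: 2 7-(methoxymethoxy)isobenzofuran-1(3H)-one
Conditions: MOMCl, i-Pr2NEt, CH2Cl2, 0 °C → rt
Reagents that add atoms: chloromethyl methyl ether, COCCl
Why: Base-mediated O-alkylation of the phenol (Williamson-type acetal ether formation) masks the oxygen that becomes the C10 hydroxyl with a group that should tolerate dissolving metal, hydride, oxidant and radical steps and leave under mild Lewis acid at the end.

Step 2
Reactants: 2 7-(methoxymethoxy)isobenzofuran-1(3H)-one; 3 (S)-2-(methoxymethyl)pyrrolidine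
Product: 4 (S)-[2-(hydroxymethyl)-6-(methoxymethoxy)phenyl][2-(methoxymethyl)pyrrolidin-1-yl]methanone
Conditions: AlMe3, toluene, 0 → 60 °C
Reagents that add atoms: none
Why: Aluminium-amide aminolysis of the lactone (Weinreb-type amidation) should open the phthalide to the tertiary benzamide that carries the chiral auxiliary and free the benzylic alcohol (future C18).

Step 3
Reactants: 4 the hydroxy benzamide; 5 allyl bromide
Product: 7 [(1R)-1-allyl-6-(hydroxymethyl)-2-(methoxymethoxy)cyclohexa-2,5-dien-1-yl][(2S)-2-(methoxymethyl)pyrrolidin-1-yl]methanone, via dipotassium dienolate 6 (not isolated)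
Conditions: KOt-Bu (1 equiv), K (2.2 equiv), NH3/THF, −78 °C; then 5; NH4Cl
Reagents that add atoms: none
Why: Asymmetric Birch reduction–alkylation of a chiral 2-alkoxybenzamide: reduction at the ipso and para carbons gives the amide dienolate, which should be allylated at C5 on the face turned away from the methoxymethyl arm of the chelated auxiliary, so that the quaternary stereocentre C5 is set here while the benzylic oxygen survives as its alkoxide.

Step 4
Reactants: 7 the allylated dienyl amide
Product: 8 [(1S)-1-allyl-2-(methoxymethoxy)cyclohexa-2,5-diene-1,6-diyl]dimethanol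
Conditions: LiH2NBH3, THF, 0 °C → rt; aq. NH4Cl
Reagents that add atoms: none
Why: Lithium amidotrihydroborate should reduce the hindered tertiary amide to the primary alcohol with C–N cleavage (amide-to-alcohol reduction), releasing auxiliary 3 for recovery and leaving the acid-labile dienol ether untouched.

Step 5
Reactants: 8 the diol
Product: 10 (3aS)-3a-allyl-4-(methoxymethoxy)-3a,6-dihydroisobenzofuran-1(3H)-one, via lactol 9 (not isolated)
Conditions: MnO2, CH2Cl2, rt
Reagents that add atoms: none
Why: Chemoselective oxidation of the allylic primary alcohol gives the enal, which should close to the lactol with the neopentyl alcohol and be oxidised again (oxidative lactonisation of a 1,4-diol), so that the carbonyl ends on C18 as in the target.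

Step 6
Reactants: 10 the dienyl butenolide
Product: 11 (3aS)-3a-allyl-4-(methoxymethoxy)-3,3a-dihydroisobenzofuran-1,6-dione
Conditions: Rh2(cap)4 (dirhodium tetracaprolactamate, 1 mol %), t-BuOOH, K2CO3, CH2Cl2, rt
Reagents that add atoms: tert-butyl hydroperoxide, CC(C)(C)OO
Why: Catalytic allylic C–H oxidation at the doubly allylic C2 methylene should convert the 1,4-diene into the cross-conjugated dienone, in which C10 becomes the alkoxy-bearing β-carbon of a vinylogous ester.

Step 7
Reactants: 11 the dienone lactone
Product: 12 (3aS,7aR)-3a-allyl-4-(methoxymethoxy)-3,3a,7,7a-tetrahydroisobenzofuran-1,6-dione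
Conditions: Zn, AcOH, THF, 0 °C
Reagents that add atoms: none
Why: Dissolving-metal conjugate reduction should remove only the ene-dione alkene C3=C4 (the electron-rich vinylogous ester arm is not reduced), which takes away the one competing radical acceptor; protonation gives the cis-fused lactone, and the C4 centre is erased again in step 14.

Step 8
Reactants: 12 the allyl keto lactone
Product: 14 2-[(3aS,7aR)-4-(methoxymethoxy)-1,6-dioxo-1,3,7,7a-tetrahydroisobenzofuran-3a(6H)-yl]acetaldehyde, via diol 13 (not isolated)
Conditions: OsO4 (cat.), NaIO4, 2,6-lutidine, dioxane/H2O, rt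
Reagents that add atoms: sodium periodate (oxygen delivered through catalytic OsO4), [Na+].[O-]I(=O)(=O)=O
Why: Lemieux–Johnson oxidation should cleave the monosubstituted allyl alkene, which is far more reactive towards OsO4 than the hindered push–pull alkene of the vinylogous ester, and give the C7 aldehyde.

Step 9
Reactants: 15 (E)-2-methylbut-2-en-1-ol
Product: 16 (E)-4,4,5,5-tetramethyl-2-(2-methylbut-2-en-1-yl)-1,3,2-dioxaborolane
Conditions: B2pin2, Pd(MeCN)4(BF4)2 (cat.), DMSO/MeOH, 50 °C
Reagents that add atoms: bis(pinacolato)diboron, CC1(C)OB(OC1(C)C)B1OC(C)(C)C(C)(C)O1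
Why: Palladium-catalysed allylic C–O borylation through a π-allyl complex (Miyaura-type allyl borylation) should give the linear allylboronate with the E geometry that later encodes the anti relationship of C7 and C8.

Step 10
Reactants: 14 the aldehyde; 16 the E allylboronate
Product: 17 (3aS,7aR)-3a-[(2R,3S)-2-hydroxy-3,4-dimethylpent-4-en-1-yl]-4-(methoxymethoxy)-3,3a,7,7a-tetrahydroisobenzofuran-1,6-dione
Conditions: (S)-TRIP (5 mol %), toluene, −30 °C; aq. work-up
Reagents that add atoms: none
Why: Chiral phosphoric acid-catalysed crotylboration through a closed chair six-membered transition state: the E boronate should give the anti adduct and the catalyst decide the aldehyde face, which sets C7 (R) and C8 (S) independently of the remote C5 centre.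

Step 11
Reactants: 17 the homoallylic alcohol
Product: 18 (2R,3S)-1-[(3aS,7aR)-4-(methoxymethoxy)-1,6-dioxo-1,3,7,7a-tetrahydroisobenzofuran-3a(6H)-yl]-3,4-dimethylpent-4-en-2-yl acetate
Conditions: Ac2O, pyridine, DMAP (cat.), CH2Cl2, 0 °C
Reagents that add atoms: acetic anhydride, CC(=O)OC(C)=O
Why: Nucleophile-catalysed acylation installs the C7 acetate of the target early, where it should also block translactonisation and lactol formation.

Step 12
Reactants: 18 the isopropenyl acetate; 19 furan-3-carbaldehyde
Product: 20 (2R,3S)-6-(furan-3-yl)-6-hydroxy-3-methyl-4-methylidene-1-[(3aS,7aR)-4-(methoxymethoxy)-1,6-dioxo-1,3,7,7a-tetrahydroisobenzofuran-3a(6H)-yl]hexan-2-yl acetate (both C12 epimers)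
Conditions: Me2AlCl (3 equiv), CH2Cl2, −78 → −20 °C
Reagents that add atoms: none
Why: Lewis acid-promoted carbonyl-ene reaction of the 1,1-disubstituted alkene with the aldehyde: the C11–C12 bond should form at the CH2 terminus and a hydrogen be taken from the allylic methyl group, which leaves the exocyclic methylene (future C20) on C9; the C12 carbinol forms as a mixture of epimers that converge in step 14.

Step 13
Reactants: 20 the ene adduct
Product: 23 tricyclic 10-O-MOM 2-oxo 12-hydroxy 3,4-dihydro precursor (1S,4R,5S,7R,8S,9S,10R; both C12 epimers), via tertiary C9 radical 21 (not isolated), via bicyclic C1 radical 22 (not isolated)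
Conditions: Fe(acac)3 (3 equiv), PhSiH3 (2.5 equiv), EtOH/(CH2OH)2, 60 °C
Reagents that add atoms: none
Why: An iron hydride formed from Fe(acac)3 and PhSiH3 should transfer a hydrogen atom to the CH2 terminus of the 1,1-disubstituted alkene (this makes the C20 methyl), the tertiary C9 radical adds to C10, the alkoxy-bearing β-carbon of the vinylogous ester, and the α-keto radical at C1 attacks C-2 of the electron-rich 3-alkylfuran in a homolytic aromatic substitution, after which trivalent iron oxidises the adduct radical and loss of a proton restores the furan. The closest known reaction type is the hydrogen-atom-transfer-initiated radical bicyclisation of polyenes through an electron-poor alkene onto an arene, combined with the iron-mediated reductive olefin (Giese) coupling that is known to join fully substituted carbons. Ring A closes in the 6-exo-trig mode and ring C in the 7-endo mode on the furan C2=C3 bond. C10 is controlled by the C5 stereocentre, because the tether reaches only the face of ring B on which C6 sits (cis A/B fusion, C19 and the C10 oxygen syn); C1 is controlled by the new C9–C10 bond, because the furan reaches only the lobe of the C1 radical that is syn-clinal to it; C9 is expected from a chair-like transition state in which the furylcarbinol arm lies pseudo-axial, anti to the pseudo-axial C8 methyl and away from the MOM ether. The step needs hydrogen-atom transfer at the unconjugated 1,1-disubstituted alkene only, attack at C10 and not at C1, and ring closure before the C1 radical is reduced; the first is secured by the hindered, conjugated nature of the other alkenes, the second by polarity and ring size, and the third is favoured by the pairing of an electrophilic radical with an electron-rich furan and by the excess of trivalent iron.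

Step 14
Reactants: 23 the tricyclic carbinol
Product: 25 tricyclic 10-O-MOM 2,12-dioxo Δ3 lactone (ene-dione; 1S,5S,7R,8S,9S,10R), via diketone 24 (not isolated)
Conditions: IBX (4 equiv), DMSO, rt → 80 °C
Reagents that add atoms: none
Why: IBX should first oxidise the furyl carbinol to the C12 ketone and then, at higher temperature, dehydrogenate the ring B ketone (IBX-mediated α,β-dehydrogenation); only C3–C4 can be desaturated because C10 and C9, the other β-carbons of the two ketones, bear no hydrogen.

Step 15
Reactants: 25 the ene-dione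
Product: 26 C2 tosylhydrazone of 25
Conditions: TsNHNH2, AcOH (cat.), EtOH/THF, rt
Reagents that add atoms: 4-methylbenzenesulfonohydrazide, Cc1ccc(cc1)S(=O)(=O)NN
Why: Hydrazone condensation should take place at the ene-dione carbonyl C2, which is far more electrophilic than the hindered furyl ketone C12 that is deactivated as a vinylogous ester of the furan oxygen.

Step 16
Reactants: 26 the tosylhydrazone
Product: 29 10-O-methoxymethyl ether of the target, via allylic diazene 27 (not isolated), via deconjugated lactone 28 (not isolated)
Conditions: catecholborane, CHCl3, 0 °C; NaOAc·3H2O, 60 °C; then DBU, rt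
Reagents that add atoms: none
Why: Reductive 1,3-transposition of an enone tosylhydrazone: hydride addition to C2, loss of sulfinate and a retro-ene loss of N2 from the allylic diazene should deliver hydrogen to C4 and move the alkene to C2=C3, after which base-mediated isomerisation returns it to conjugation with the lactone (C3=C4) and leaves C2 as CH2.

Step 17
Reactants: 29 the MOM ether
Product: 30 target CNP0329797.1
Conditions: ZnBr2, n-PrSH, CH2Cl2, 0 °C
Reagents that add atoms: none
Why: Lewis acid/thiol cleavage of the methoxymethyl acetal should free the tertiary C10 hydroxyl without touching the acetate, the lactone or the furan.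

Compound list

1 | 7-hydroxyisobenzofuran-1(3H)-one | O=C1OCc2cccc(O)c21 | starting material
2 | 7-(methoxymethoxy)isobenzofuran-1(3H)-one | O=C1OCc2cccc(OCOC)c21 | intermediate
3 | (S)-2-(methoxymethyl)pyrrolidine | COC[C@@H]1CCCN1 | starting material
4 | (S)-[2-(hydroxymethyl)-6-(methoxymethoxy)phenyl][2-(methoxymethyl)pyrrolidin-1-yl]methanone | COC[C@@H]1CCCN1C(=O)c1c(CO)cccc1OCOC | intermediate
5 | allyl bromide | C=CCBr | starting material
6 | dipotassium amide dienolate alkoxide from Birch reduction of 4 (not isolated) | COC[C@@H]1CCCN1C([O-])=C1C(OCOC)=CCC=C1C[O-].[K+].[K+] | intermediate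
7 | [(1R)-1-allyl-6-(hydroxymethyl)-2-(methoxymethoxy)cyclohexa-2,5-dien-1-yl][(2S)-2-(methoxymethyl)pyrrolidin-1-yl]methanone | C=CC[C@]1(C(=O)N2CCC[C@H]2COC)C(OCOC)=CCC=C1CO | intermediate
8 | [(1S)-1-allyl-2-(methoxymethoxy)cyclohexa-2,5-diene-1,6-diyl]dimethanol | C=CC[C@]1(CO)C(OCOC)=CCC=C1CO | intermediate
9 | lactol of 10 (not isolated) | C=CC[C@@]12COC(O)C1=CCC=C2OCOC | intermediate
10 | (3aS)-3a-allyl-4-(methoxymethoxy)-3a,6-dihydroisobenzofuran-1(3H)-one | C=CC[C@@]12COC(=O)C1=CCC=C2OCOC | intermediate
11 | (3aS)-3a-allyl-4-(methoxymethoxy)-3,3a-dihydroisobenzofuran-1,6-dione | C=CC[C@@]12COC(=O)C1=CC(=O)C=C2OCOC | intermediate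
12 | (3aS,7aR)-3a-allyl-4-(methoxymethoxy)-3,3a,7,7a-tetrahydroisobenzofuran-1,6-dione | C=CC[C@@]12COC(=O)[C@@H]1CC(=O)C=C2OCOC | intermediate
13 | 2,3-dihydroxypropyl analogue of 12 (not isolated) | OCC(O)C[C@@]12COC(=O)[C@@H]1CC(=O)C=C2OCOC | intermediate
14 | 2-[(3aS,7aR)-4-(methoxymethoxy)-1,6-dioxo-1,3,7,7a-tetrahydroisobenzofuran-3a(6H)-yl]acetaldehyde | O=CC[C@@]12COC(=O)[C@@H]1CC(=O)C=C2OCOC | intermediate
15 | (E)-2-methylbut-2-en-1-ol | C/C=C(\C)CO | starting material
16 | (E)-4,4,5,5-tetramethyl-2-(2-methylbut-2-en-1-yl)-1,3,2-dioxaborolane | C/C=C(\C)CB1OC(C)(C)C(C)(C)O1 | intermediate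
17 | (3aS,7aR)-3a-[(2R,3S)-2-hydroxy-3,4-dimethylpent-4-en-1-yl]-4-(methoxymethoxy)-3,3a,7,7a-tetrahydroisobenzofuran-1,6-dione | C=C(C)[C@H](C)[C@H](O)C[C@@]12COC(=O)[C@@H]1CC(=O)C=C2OCOC | intermediate
18 | (2R,3S)-1-[(3aS,7aR)-4-(methoxymethoxy)-1,6-dioxo-1,3,7,7a-tetrahydroisobenzofuran-3a(6H)-yl]-3,4-dimethylpent-4-en-2-yl acetate | C=C(C)[C@H](C)[C@H](OC(C)=O)C[C@@]12COC(=O)[C@@H]1CC(=O)C=C2OCOC | intermediate
19 | furan-3-carbaldehyde | O=Cc1ccoc1 | starting material
20 | ene adduct: 7-acetate with C9 exocyclic methylene and C12 furyl carbinol (C12 epimers) | C=C(CC(O)c1ccoc1)[C@H](C)[C@H](OC(C)=O)C[C@@]12COC(=O)[C@@H]1CC(=O)C=C2OCOC | intermediate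
21 | tertiary C9 radical from 20 (not isolated) | C[C](CC(O)c1ccoc1)[C@H](C)[C@H](OC(C)=O)C[C@@]12COC(=O)[C@@H]1CC(=O)C=C2OCOC | intermediate
22 | ring A-closed α-keto C1 radical (not isolated) | CC(=O)O[C@@H]1C[C@@]23COC(=O)[C@@H]2CC(=O)[CH][C@@]3(OCOC)[C@@](C)(CC(O)c2ccoc2)[C@@H]1C | intermediate
23 | tricyclic 10-O-MOM 2-oxo 12-hydroxy 3,4-dihydro precursor (C12 epimers) | CC(=O)O[C@@H]1C[C@@]23COC(=O)[C@@H]2CC(=O)[C@H]2c4occc4C(O)C[C@@](C)([C@@H]1C)[C@]23OCOC | intermediate
24 | tricyclic 10-O-MOM 2,12-dioxo 3,4-dihydro compound (not isolated in step 14) | CC(=O)O[C@@H]1C[C@@]23COC(=O)[C@@H]2CC(=O)[C@H]2c4occc4C(=O)C[C@@](C)([C@@H]1C)[C@]23OCOC | intermediate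
25 | tricyclic 10-O-MOM 2,12-dioxo Δ3 lactone (ene-dione) | CC(=O)O[C@@H]1C[C@@]23COC(=O)C2=CC(=O)[C@H]2c4occc4C(=O)C[C@@](C)([C@@H]1C)[C@]23OCOC | intermediate
26 | C2 tosylhydrazone of 25 | CC(=O)O[C@@H]1C[C@@]23COC(=O)C2=CC(=NNS(=O)(=O)c2ccc(C)cc2)[C@H]2c4occc4C(=O)C[C@@](C)([C@@H]1C)[C@]23OCOC | intermediate
27 | allylic C2 diazene (not isolated) | CC(=O)O[C@@H]1C[C@@]23COC(=O)C2=CC(N=N)[C@H]2c4occc4C(=O)C[C@@](C)([C@@H]1C)[C@]23OCOC | intermediate
28 | Δ2 deconjugated lactone (not isolated) | CC(=O)O[C@@H]1C[C@@]23COC(=O)C2C=C[C@H]2c4occc4C(=O)C[C@@](C)([C@@H]1C)[C@]23OCOC | intermediate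
29 | 10-O-methoxymethyl ether of the target | CC(=O)O[C@@H]1C[C@@]23COC(=O)C2=CC[C@H]2c4occc4C(=O)C[C@@](C)([C@@H]1C)[C@]23OCOC | intermediate
30 | CNP0329797.1 (1R,5S,7R,8S,9S,10R) | CC(=O)O[C@@H]1C[C@@]23COC(=O)C2=CC[C@H]2c4occc4C(=O)C[C@@](C)([C@@H]1C)[C@]23O | target

Total step count: 17. Longest linear sequence: 16 steps (1 → 30 through steps 1–8 and 10–17; step 9 is a one-step side branch).

Steps most likely to fail

Step 13. The C1 radical may be reduced before it reaches the furan, so that only ring A closes; the C9 radical may also give the C9 epimer or merely isomerise the alkene. The fallback separates the two bond formations and makes the second one by polar chemistry. It sets out from 18: the ene reaction of step 12 is run with 2-bromofuran-3-carbaldehyde (O=Cc1ccoc1Br) to give bromofuryl carbinol F1. An iron-mediated reductive radical conjugate addition (Fe(acac)3, PhSiH3, EtOH) then closes ring A only and gives the bicyclic ketone F2. Dess–Martin oxidation gives the bromofuryl ketone F3. Palladium-catalysed intramolecular α-arylation of the ring B ketone (Pd(OAc)2, Xantphos, K3PO4, toluene, 80 °C), in which only the C1 enolate can reach the activated C–Br bond, joins C1 to C16. The fallback comes back to the route at 24, which is dehydrogenated with IBX as in the second stage of step 14.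

Step 12. Hydrogen may be taken from C8 instead of the methyl group in the ene reaction, or the Lewis acid may cleave the vinylogous acetal. The fallback replaces the ene reaction by an allyl-metal addition. It sets out from 18: catalytic SeO2 with t-BuOOH hydroxylates the isopropenyl methyl group to give allylic alcohol F4. PPh3/CBr4 gives allylic bromide F5. An indium-mediated Barbier allylation of 19 in THF/H2O, which bonds through the CH2 terminus of the allyl unit, comes back to the route at 20.

Step 16. The borane may reduce the furyl ketone as well, or the hydrazone may be reduced without clean transposition. The fallback removes the C2 oxygen through a π-allyl complex instead of a diazene. It sets out from 25: Luche reduction (NaBH4, CeCl3, MeOH, −78 °C) gives the C2 allylic alcohol F6. Acetylation gives allylic acetate F7. Formate hydrogenolysis with zerovalent palladium (Pd(PPh3)4, HCO2NH4, dioxane, 80 °C) gives the alkene as a mixture of 28 and its conjugated isomer, and DBU converges both on 29, where the fallback comes back to the route.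

Further compounds
F1 | step 13 | 2-bromofuran-3-yl analogue of 20 (C12 epimers) | C=C(CC(O)c1ccoc1Br)[C@H](C)[C@H](OC(C)=O)C[C@@]12COC(=O)[C@@H]1CC(=O)C=C2OCOC
F2 | step 13 | ring A-closed bicyclic ketone with C1 as CH2 and a 2-bromofuran-3-yl carbinol arm | CC(=O)O[C@@H]1C[C@@]23COC(=O)[C@@H]2CC(=O)C[C@@]3(OCOC)[C@@](C)(CC(O)c2ccoc2Br)[C@@H]1C
F3 | step 13 | C12 ketone of F2 | CC(=O)O[C@@H]1C[C@@]23COC(=O)[C@@H]2CC(=O)C[C@@]3(OCOC)[C@@](C)(CC(=O)c2ccoc2Br)[C@@H]1C
F4 | step 12 | allylic alcohol from 18 (hydroxymethyl in place of the isopropenyl methyl) | C=C(CO)[C@H](C)[C@H](OC(C)=O)C[C@@]12COC(=O)[C@@H]1CC(=O)C=C2OCOC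
F5 | step 12 | allylic bromide from F4 | C=C(CBr)[C@H](C)[C@H](OC(C)=O)C[C@@]12COC(=O)[C@@H]1CC(=O)C=C2OCOC
F6 | step 16 | C2 allylic alcohol from 25 (C2 epimers) | CC(=O)O[C@@H]1C[C@@]23COC(=O)C2=CC(O)[C@H]2c4occc4C(=O)C[C@@](C)([C@@H]1C)[C@]23OCOC
F7 | step 16 | C2 allylic acetate from F6 | CC(=O)O[C@@H]1C[C@@]23COC(=O)C2=CC(OC(C)=O)[C@H]2c4occc4C(=O)C[C@@](C)([C@@H]1C)[C@]23OCOC
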